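Two questions stand on the board, and I answer them by deciding which of the next flasks to charge first.

common to all: L 0.30 M

|  | J | X | G | remark | time |
|---|---|---|---|---|---|
| north-west | 1.3 equiv | 0.57 equiv | 0.30 M | run made earlier |  |
| north-east | 1.3 equiv | 5.7 equiv | 0.30 M | run made earlier |  |
| autumn | 1.30 equiv | 0.800 equiv | 0.300 M |  | 4.0 min |
| dusk | 1.30 equiv | 2.50 equiv | 0.300 M |  | 4.0 min |
| summer | 1.30 equiv | 8.00 equiv | 0.300 M |  | 4.0 min |

- north-west (time / min: E / %, L / %): 0.333: 34.6, 51.6; 1.00: 39.8, 35.8; 2.00: 36.4, 28.9; 3.00: 29.3, 28.3
- north-east (time / min: E / %, L / %): 0.333: 20.4, 9.2; 1.00: 18.5, 3.1; 2.00: 12.3, 0.8; 3.00: 10.8, 1.1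

(scatter of a reading: 1 percentage point)

- amount of E at the end, in percent of the L charged for autumn, dusk, summer, in this order
- the course of these numbers from the first flask to the last (falls, then rises / falls all the way / rises all the way / hardly changes / rises, then falls)

- the analysis behind the earlier runs scatters by 1 percentage point, standard deviation
- steps under discussion: J + G -> D; L + J <-> E; L + X -> Q
- "hardly changes" means that all values lie within two and a half points (for a concentration: within two and a half percent of the largest)

The two earlier runs have the same charge of L, J and G and differ in X, so I read what X does to E after its early rise. From 1.00 min to 3.00 min the north-west run gives 0.153 min⁻¹ for the leak of E, the rate at which E falls divided by the E standing, averaged between those two readings. It is a net figure, what E gives up less what forms again from L and J, and it is no constant: the two stretches of that north-west window read 0.0893 min⁻¹ and 0.217 min⁻¹, so I use it as a rough average. Over the same times the north-east run, with ten times the X, gives 0.269 min⁻¹, a faster leak, read through a scatter of 1 percentage point. I take this to mean that E gives back L and J, and that X catches part of that L as Q.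

If I assume each average holds on to 4.0 min, my estimate of E is 25.1% for the north-west charge and 8.25% for the north-east charge. Between these two I let E fall as a power of X, with exponent 0.484. My reckoning then gives 21.3% for autumn, 12.3% for dusk and 7.00% for summer. Autumn stands above the other two, so I charge autumn first and leave L, J and G as they are.

The forecast gives 22%, 11% and 6%, a course that falls all the way, and its ground is: “E forms early and then reverts to L + J, and X drains the released L irreversibly”.

The flasks give 24.1%, 12.7% and 5.75%, a course that falls all the way.

    J + G → D (k = 0.220 L mol⁻¹ s⁻¹)
    L + J ⇌ E (K = 22.0 L mol⁻¹, k = 0.120 L mol⁻¹ s⁻¹)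
    L + X → Q (k = 0.0620 L mol⁻¹ s⁻¹)

Between 2.00 min and 4.00 min the autumn flask goes from 32.8% to 24.1% of E, a leak of 0.153 min⁻¹ against the 0.153 min⁻¹ read in the north-west run, while the summer flask goes from 10.6% to 5.75%, a leak of 0.306 min⁻¹, above the 0.269 min⁻¹ of the north-east run and twice the autumn leak. In the autumn flask, counting the forward step to E alone, L passes to Q at 0.32 times the rate at which it passes to E at the start, and at 4.00 min that ratio has risen to 1.0.

The runs stem from a simulated flask with made-up constants.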